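**Retrosynthetic overview**
- The strategy rests on the substitution pattern of ring A: OH on C1, the ether oxygen on C2, and Br on C3 and C5. If C1–OH is read as a former C1–CHO and C2–O as a former C2–F, ring A becomes 3,5-dibromo-2-fluorobenzaldehyde. Ring B is simply 2,4-dibromophenol.
- Disconnections: (i) C1–OH back to C1–OCHO and then to C1–CHO (formate cleavage, Baeyer–Villiger); (ii) the O–C2 bond of ring A back to 2,4-dibromophenoxide and the aryl fluoride (SNAr); (iii) the four C–Br bonds back to phenol and 2-fluorobenzaldehyde.
- No ring is formed. Both benzene rings are purchased, each is brominated separately before the union, and they are then joined through oxygen. No bromination is carried out after the coupling.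

Key step: step 4

Assumption: the SMILES carries no stereodescriptor, and the molecule has no stereocentre and no hindered axis. It is therefore treated as achiral and no enantiomer has to be selected.

**Step 1**
Reactants: 1 phenol
Product: 2 2,4-dibromophenol
Conditions: Br2 (2.0 equiv, slow addition), CH2Cl2, 0 °C to rt
Reagents that add atoms: bromine, BrBr
Why: Electrophilic aromatic bromination (SEAr), in which the hydroxyl group activates its para and ortho carbons, each bromine slows the next substitution, and exactly two equivalents of Br2 added cold in a non-ionising solvent should stop the reaction at the 2,4-dibromide before the second ortho carbon reacts.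

**Step 2**
Reactants: 3 2-fluorobenzaldehyde
Product: 4 5-bromo-2-fluorobenzaldehyde
Conditions: NBS (1.05 equiv), conc. H2SO4, rt to 40 °C
Reagents that add atoms: N-bromosuccinimide (NBS), O=C1CCC(=O)N1Br
Why: SEAr with acid-activated NBS, in which C5 is para to the π-donating fluorine and meta to the protonated formyl group so that both substituents select the same carbon, while the strongly acidic ionic medium suppresses radical attack on the formyl C–H.

**Step 3**
Reactants: 4 5-bromo-2-fluorobenzaldehyde
Product: 5 3,5-dibromo-2-fluorobenzaldehyde
Conditions: NBS (1.3 equiv), conc. H2SO4, 60 °C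
Reagents that add atoms: N-bromosuccinimide (NBS), O=C1CCC(=O)N1Br
Why: Bromination of a deactivated arene with NBS/H2SO4 (SEAr), in which C3 is the only free carbon both ortho to fluorine and meta to the formyl group, whereas C4 and C6 are favoured only by the weakly directing C5 bromine and lie para and ortho to the acceptor, so the second bromine should enter at C3 once heating compensates for the lower ring reactivity.

**Step 4**
Reactants: 2 2,4-dibromophenol; 5 3,5-dibromo-2-fluorobenzaldehyde
Product: 7 3,5-dibromo-2-(2,4-dibromophenoxy)benzaldehyde, via potassium 2,4-dibromophenoxide 6 (not isolated)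
Conditions: 2 (1.1 equiv), K2CO3 (1.5 equiv), dry DMSO, 80–90 °C, N2
Reagents that add atoms: none
Why: K2CO3 converts 2 into phenoxide 6, whose oxygen attacks C2 of 5 in an addition–elimination SNAr; the negative charge of the transient Meisenheimer-type σ-adduct falls on C1, C3 and C5, where the formyl group accepts it by resonance and the two bromines lower it inductively, and loss of fluoride then rearomatises ring A. The closest known reaction type is the carbonate-mediated displacement of fluoride from 2-fluorobenzaldehydes by phenoxides to give 2-aryloxybenzaldehydes. Only the O–C2 bond between the two rings is formed, so no ring is closed and no stereocentre is created. The selectivity required is replacement of the single C–F bond in the presence of four C–Br bonds, and it is secured because only C2 lies ortho to the formyl acceptor, the bromines of 5 are meta to it, those of 6 sit on an electron-rich ring, fluoride is the best leaving group when addition is rate-limiting, and no transition metal is present to activate C–Br. Dry DMSO and a slight excess of 2 should keep hydroxide (and the amine impurities that hot DMF releases) from competing for C2, and the aldehyde has no α-hydrogen for carbonate to remove.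

**Step 5**
Reactants: 7 3,5-dibromo-2-(2,4-dibromophenoxy)benzaldehyde
Product: 8 3,5-dibromo-2-(2,4-dibromophenoxy)phenyl formate
Conditions: mCPBA (2 equiv), CH2Cl2, rt to reflux; aq. Na2SO3 then brief aq. NaHCO3 wash; used crude
Reagents that add atoms: mCPBA (3-chloroperoxybenzoic acid), O=C(OO)c1cccc(Cl)c1
Why: Baeyer–Villiger oxidation of an aryl aldehyde (Dakin-type outcome), in which the peracid adds to the formyl carbon and ring carbon C1 of the Criegee adduct, supported by the lone pair of the ortho aryloxy oxygen, should migrate to oxygen in preference to hydrogen, while the aryl bromides and the diaryl ether are inert to peracid.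

**Step 6**
Reactants: 8 3,5-dibromo-2-(2,4-dibromophenoxy)phenyl formate
Product: 9 3,5-dibromo-2-(2,4-dibromophenoxy)phenol (target, achiral)
Conditions: K2CO3 (0.2 equiv), MeOH–THF, 0 °C to rt; then 1 M HCl wash
Reagents that add atoms: none
Why: Base-catalysed methanolysis (transesterification) of a highly electrophilic aryl formate, in which methoxide adds to the formyl carbon and expels the stabilised bromophenoxide under conditions too mild to affect the diaryl ether or the C–Br bonds, and the acidic wash returns the free OH at C1.

**Compound list**
1 | phenol | Oc1ccccc1 | starting material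
2 | 2,4-dibromophenol | Oc1ccc(Br)cc1Br | intermediate
3 | 2-fluorobenzaldehyde | O=Cc1ccccc1F | starting material
4 | 5-bromo-2-fluorobenzaldehyde | O=Cc1cc(Br)ccc1F | intermediate
5 | 3,5-dibromo-2-fluorobenzaldehyde | O=Cc1cc(Br)cc(Br)c1F | intermediate
6 | potassium 2,4-dibromophenoxide (not isolated) | [K+].[O-]c1ccc(Br)cc1Br | intermediate
7 | 3,5-dibromo-2-(2,4-dibromophenoxy)benzaldehyde | O=Cc1cc(Br)cc(Br)c1Oc1ccc(Br)cc1Br | intermediate
8 | 3,5-dibromo-2-(2,4-dibromophenoxy)phenyl formate | O=COc1cc(Br)cc(Br)c1Oc1ccc(Br)cc1Br | intermediate
9 | 3,5-dibromo-2-(2,4-dibromophenoxy)phenol | Oc1cc(Br)cc(Br)c1Oc1ccc(Br)cc1Br | target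

**Total step count:** 6
**Longest linear sequence:** 5 steps (3 → 4 → 5 → 7 → 8 → 9). The phenol branch adds one step and joins at step 4.

**Steps most likely to fail**

1. **Step 5.**
   - Risk: the two bromines meta to C1 lower the migratory aptitude of ring A. Hydrogen migration in the Criegee adduct may then compete with aryl migration, so the formyl group is oxidised in place rather than excised.
   - Fallback from 7, rejoining at 9 (bypassing 8): the competing hydrogen is replaced by a methyl group before the oxidation.
   - MeMgBr (THF, −78 °C) is too poor an exchange reagent to touch the C–Br bonds at that temperature. It should give racemic 1-[3,5-dibromo-2-(2,4-dibromophenoxy)phenyl]ethanol F1.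
   - Dess–Martin periodinane in CH2Cl2 should then give 1-[3,5-dibromo-2-(2,4-dibromophenoxy)phenyl]ethanone F2.
   - Baeyer–Villiger oxidation with trifluoroperacetic acid (urea·H2O2, TFAA, Na2HPO4, CH2Cl2) now sets aryl only against methyl migration, and aryl is preferred. This should give 3,5-dibromo-2-(2,4-dibromophenoxy)phenyl acetate F3.
   - K2CO3 in MeOH cleaves F3 to 9.

2. **Step 3.**
   - Risk: the second electrophilic substitution may stall or lose regioselectivity on a ring bearing three deactivating groups. Prolonged heating in acidic bromine(I) may also degrade the formyl group oxidatively.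
   - Fallback from 4, rejoining at 5: the bromine is installed by directed metalation instead of SEAr.
   - Ethylene glycol, cat. TsOH and toluene (Dean–Stark) should give 2-(5-bromo-2-fluorophenyl)-1,3-dioxolane F4.
   - LDA (THF, −78 °C) should remove the only proton ortho to fluorine and give 2-(5-bromo-2-fluoro-3-lithiophenyl)-1,3-dioxolane F5. This species is kept at −78 °C to prevent loss of LiF.
   - Quenching with 1,2-dibromotetrachloroethane should give 2-(3,5-dibromo-2-fluorophenyl)-1,3-dioxolane F6.
   - Aqueous HCl in THF releases aldehyde 5.

3. **Step 4.**
   - Risk: a weakly nucleophilic, ortho-substituted phenoxide adds slowly to a carbon flanked on both sides. Displacement by adventitious hydroxide or base-induced degradation of the aldehyde may then take over.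
   - Fallback from 5, rejoining at 7: the polarity of the union is reversed, so ring A supplies the oxygen and ring B the electrophilic carbon.
   - The small nucleophile hydroxide (KOH, DMSO–H2O, 60–80 °C, then acid) should convert 5 into 3,5-dibromo-2-hydroxybenzaldehyde F7, which is also a catalogue compound.
   - Separately, 1,3-dibromobenzene is condensed with iodyl sulfate (from I2 and KIO3 in conc. H2SO4). Aqueous NaBF4 then precipitates bis(2,4-dibromophenyl)iodonium tetrafluoroborate F8.
   - Treating F7 with t-BuOK and F8 in THF (rt to 40 °C, no metal) should transfer one 2,4-dibromophenyl group to the phenoxide oxygen by ligand coupling at iodine(III) and give 7.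

**Further compounds**
F1 | step 5 | 1-[3,5-dibromo-2-(2,4-dibromophenoxy)phenyl]ethanol (racemic) | CC(O)c1cc(Br)cc(Br)c1Oc1ccc(Br)cc1Br
F2 | step 5 | 1-[3,5-dibromo-2-(2,4-dibromophenoxy)phenyl]ethanone | CC(=O)c1cc(Br)cc(Br)c1Oc1ccc(Br)cc1Br
F3 | step 5 | 3,5-dibromo-2-(2,4-dibromophenoxy)phenyl acetate | CC(=O)Oc1cc(Br)cc(Br)c1Oc1ccc(Br)cc1Br
F4 | step 3 | 2-(5-bromo-2-fluorophenyl)-1,3-dioxolane | Fc1ccc(Br)cc1C1OCCO1
F5 | step 3 | 2-(5-bromo-2-fluoro-3-lithiophenyl)-1,3-dioxolane | [Li]c1cc(Br)cc(C2OCCO2)c1F
F6 | step 3 | 2-(3,5-dibromo-2-fluorophenyl)-1,3-dioxolane | Fc1c(Br)cc(Br)cc1C1OCCO1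
F7 | step 4 | 3,5-dibromo-2-hydroxybenzaldehyde | O=Cc1cc(Br)cc(Br)c1O
F8 | step 4 | bis(2,4-dibromophenyl)iodonium tetrafluoroborate | Brc1ccc([I+]c2ccc(Br)cc2Br)c(Br)c1.F[B-](F)(F)F
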